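**Retrosynthetic overview**

1. The vanillate is attached last, to the less hindered C-6 hydroxyl of a triol. The C-6 carbinol comes from a hydroxyl-directed anti reduction of a C-6 ketone, itself released from a benzodithiole.
2. The seven-membered ring is formed second: an intramolecular carbonyl-ene reaction makes the C-3a–C-4 bond, the C-4 carbinol and the C-8=C-8a alkene in one step.
3. The five-membered ring is bought (cyclopentenone); its C-3 tertiary carbinol comes from a catalyst-controlled methyl addition to the enone.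
4. Key bond C-6–C-7: 1,6-conjugate addition of a lithiated benzodithiole (the C-6 carbonyl carbon as an acyl anion equivalent) to the electrophilic terminus of 3-isopropenylcyclopentenone.
5. Building blocks: 3-ethoxycyclopentenone, isopropenylmagnesium bromide, 3-methylbutanal, a benzodithiolylium salt (organocatalytic α-alkylation sets C-5) and O-acetylvanillic acid.

Assumption: atom labels are the azulene locants of the target (C-3 tertiary carbinol, C-3a, C-4 free secondary carbinol, C-5 isopropyl, C-6 ester carbinol, C-7, C-8 methyl, C-8a); the catalyst enantiomer named in step 2 is taken to give the configuration drawn, and the mirror-image catalyst is used if the sense of induction proves opposite; the ligand enantiomer for step 5 is chosen by trial.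

**Step 1**
Reactants: 1 3-ethoxycyclopent-2-en-1-one; 2 prop-1-en-2-ylmagnesium bromide
Product: 4 3-(prop-1-en-2-yl)cyclopent-2-en-1-one, via bromomagnesium alkoxide adduct 3 (not isolated)
Conditions: THF, 0 °C; then 1 M aq. HCl, 0 °C
Reagents that add atoms: water (O)
Why: Stork–Danheiser enone transposition: 1,2-addition of the Grignard reagent to the vinylogous ester, then acid hydrolysis of the enol ether with loss of the tertiary oxygen gives the 3-substituted dienone; no stereocentre is formed.

**Step 2**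
Reactants: 5 3-methylbutanal; 6 1,3-benzodithiol-1-ium tetrafluoroborate
Product: 8 (2S)-2-(2H-1,3-benzodithiol-2-yl)-3-methylbutan-1-ol, via benzodithiolyl aldehyde 7 (not isolated)
Conditions: (5S)-5-benzyl-2,2,3-trimethylimidazolidin-4-one·PhCO2H (20 mol %), NaH2PO4, MeCN/H2O, 0 °C; then NaBH4, MeOH, 0 °C
Reagents that add atoms: none
Why: Enamine-catalysed SN1-type α-alkylation of the aldehyde by the stabilised benzodithiolylium cation (Cozzi alkylation); the benzyl group of the imidazolidinone shields one enamine face and sets the isopropyl-bearing centre (future C-5), which is secured against epimerisation by the in-situ borohydride reduction.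

**Step 3**
Reactants: 8 (2S)-2-(2H-1,3-benzodithiol-2-yl)-3-methylbutan-1-ol
Product: 9 tert-butyl{[(2S)-2-(2H-1,3-benzodithiol-2-yl)-3-methylbutyl]oxy}dimethylsilane
Conditions: TBSCl, imidazole, DMF, 23 °C
Reagents that add atoms: tert-butyldimethylsilyl chloride, CC(C)(C)[Si](C)(C)Cl
Why: Standard silylation of the primary alcohol protects the future C-4 oxygen against the organolithium and organozinc steps; the stereocentre is untouched.

**Step 4**
Reactants: 9 tert-butyl{[(2S)-2-(2H-1,3-benzodithiol-2-yl)-3-methylbutyl]oxy}dimethylsilane; 4 3-(prop-1-en-2-yl)cyclopent-2-en-1-one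
Product: 12 3-{1-[2-((2S)-1-{[tert-butyl(dimethyl)silyl]oxy}-3-methylbutan-2-yl)-2H-1,3-benzodithiol-2-yl]propan-2-yl}cyclopent-2-en-1-one, via 2-lithio-1,3-benzodithiole 10 (not isolated), via lithium dienolate 11 (not isolated)
Conditions: n-BuLi, THF/DMPU, −78 °C; then 4, −78 → −40 °C; t-BuOH, 0 °C; aq. NH4Cl
Reagents that add atoms: none
Why: Proposed new method: 1,6-conjugate addition of the 2-lithiobenzodithiole (acyl anion equivalent, future C-6) to the terminal CH2 (future C-7) of the dienone, which joins two normally electrophilic carbons; the polar cosolvent gives a solvent-separated ion pair that disfavours 1,2-attack, the β-carbon is fully substituted so the unhindered δ-carbon is attacked, and the dienolate is protonated under equilibration to the conjugated enone (the new methine is a 1:1 epimer mixture that is erased in step 8); the closest known reactions are 1,4-additions of 2-lithio-1,3-dithianes to enones in HMPA and 1,6-additions of cuprates to 3-alkenylcycloalkenones.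

**Step 5**
Reactants: 12 3-{1-[2-((2S)-1-{[tert-butyl(dimethyl)silyl]oxy}-3-methylbutan-2-yl)-2H-1,3-benzodithiol-2-yl]propan-2-yl}cyclopent-2-en-1-one
Product: 13 (1S)-3-{1-[2-((2S)-1-{[tert-butyl(dimethyl)silyl]oxy}-3-methylbutan-2-yl)-2H-1,3-benzodithiol-2-yl]propan-2-yl}-1-methylcyclopent-2-en-1-ol
Conditions: Me2Zn, Ti(OiPr)4, bis(sulfonamide) diol ligand from trans-cyclohexane-1,2-diamine and camphorsulfonic acid (10 mol %, the ligand enantiomer that delivers the S carbinol), toluene/hexane, 23 °C; aq. NH4Cl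
Reagents that add atoms: dimethylzinc, C[Zn]C
Why: Walsh-type titanium-catalysed enantioselective 1,2-addition of dimethylzinc to a cyclic enone; the chiral titanium complex selects the enone face and sets the tertiary carbinol (future C-3, S), and the minor C-3 epimer is a diastereomer that can be removed.

**Step 6**
Reactants: 13 (1S)-3-{1-[2-((2S)-1-{[tert-butyl(dimethyl)silyl]oxy}-3-methylbutan-2-yl)-2H-1,3-benzodithiol-2-yl]propan-2-yl}-1-methylcyclopent-2-en-1-ol
Product: 14 (1S)-3-{1-[2-((2S)-1-hydroxy-3-methylbutan-2-yl)-2H-1,3-benzodithiol-2-yl]propan-2-yl}-1-methylcyclopent-2-en-1-ol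
Conditions: Bu4NF, THF, 0 → 23 °C
Reagents that add atoms: none
Why: Fluoride cleavage of the silyl ether under non-acidic conditions leaves the tertiary allylic alcohol and the thioketal intact; no stereocentre is affected.

**Step 7**
Reactants: 14 (1S)-3-{1-[2-((2S)-1-hydroxy-3-methylbutan-2-yl)-2H-1,3-benzodithiol-2-yl]propan-2-yl}-1-methylcyclopent-2-en-1-ol
Product: 15 (2S)-2-{2-[2-((3S)-3-hydroxy-3-methylcyclopent-1-en-1-yl)propyl]-2H-1,3-benzodithiol-2-yl}-3-methylbutanal
Conditions: SO3·pyridine, DMSO, i-Pr2NEt, CH2Cl2, 0 °C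
Reagents that add atoms: none
Why: Parikh–Doering oxidation converts only the primary alcohol (the tertiary one cannot be oxidised) and tolerates the sulfur atoms; the mild base and low temperature keep the α-stereocentre.

**Step 8**
Reactants: 15 (2S)-2-{2-[2-((3S)-3-hydroxy-3-methylcyclopent-1-en-1-yl)propyl]-2H-1,3-benzodithiol-2-yl}-3-methylbutanal
Product: 16 (3S,3aS,4S,5S)-3,8-dimethyl-5-(propan-2-yl)-2,3,3a,4,5,7-hexahydro-1H-spiro[azulene-6,2'-[1,3]benzodithiole]-3,4-diol
Conditions: Me2AlCl (2.5 equiv), CH2Cl2, −78 → −20 °C; H2O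
Reagents that add atoms: none
Why: Lewis acid-promoted intramolecular carbonyl-ene (Prins-type) cyclisation: the aldehyde carbon bonds to the less substituted alkene carbon (C-3a) and the hydrogen is taken from the exocyclic methine, which closes the seven-membered ring and gives the tetrasubstituted C-8=C-8a alkene from both methine epimers; aluminium bound to the C-3 alkoxide delivers the aldehyde to the same face, so C-4 lies cis to the C-3 oxygen on the five-membered ring (H-3a trans to 3-OH), and a chair-like chelate with the isopropyl-bearing carbon pseudo-equatorial places 4-OH syn to 3-OH and cis to the isopropyl group.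

**Step 9**
Reactants: 16 (3S,3aS,4S,5S)-3,8-dimethyl-5-(propan-2-yl)-2,3,3a,4,5,7-hexahydro-1H-spiro[azulene-6,2'-[1,3]benzodithiole]-3,4-diol
Product: 17 (3S,3aS,4S,5S)-3,4-dihydroxy-3,8-dimethyl-5-(propan-2-yl)-2,3,3a,4,5,7-hexahydroazulen-6(1H)-one
Conditions: HgO, 35% aq. HBF4, THF, 0 °C
Reagents that add atoms: water (O)
Why: Thiophilic mercury-assisted hydrolysis of the benzodithiole thioketal releases the C-6 ketone from the acyl anion carrier; short contact at 0 °C and immediate use avoid epimerisation of the α-stereocentre C-5.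

**Step 10**
Reactants: 17 (3S,3aS,4S,5S)-3,4-dihydroxy-3,8-dimethyl-5-(propan-2-yl)-2,3,3a,4,5,7-hexahydroazulen-6(1H)-one
Product: 18 (3S,3aS,4R,5R,6S)-3,8-dimethyl-5-(propan-2-yl)-1,2,3,3a,4,5,6,7-octahydroazulene-3,4,6-triol
Conditions: Me4NBH(OAc)3, MeCN/AcOH, −30 °C
Reagents that add atoms: none
Why: Evans–Saksena hydroxyl-directed reduction: the acetoxyborohydride exchanges onto the C-4 hydroxyl and delivers hydride intramolecularly to the same face of the β-ketone, which gives the 4,6-anti (trans) diol and so the (6S) carbinol trans to the isopropyl group.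

**Step 11**
Reactants: 18 (3S,3aS,4R,5R,6S)-3,8-dimethyl-5-(propan-2-yl)-1,2,3,3a,4,5,6,7-octahydroazulene-3,4,6-triol; 19 4-acetoxy-3-methoxybenzoic acid
Product: 20 (3S,3aS,4R,5S,6S)-3,4-dihydroxy-3,8-dimethyl-5-(propan-2-yl)-1,2,3,3a,4,5,6,7-octahydroazulen-6-yl 4-acetoxy-3-methoxybenzoate
Conditions: EDC·HCl, DMAP (cat.), CH2Cl2, −20 → 0 °C
Reagents that add atoms: none
Why: Steglich esterification with 1.05 equiv of acid acylates the C-6 hydroxyl, which has a CH2 neighbour, in preference to the C-4 hydroxyl (flanked by two methines and hydrogen-bonded to the cis C-3 hydroxyl) and the unreactive tertiary C-3 hydroxyl; no stereocentre is touched.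

**Step 12**
Reactants: 20 (3S,3aS,4R,5S,6S)-3,4-dihydroxy-3,8-dimethyl-5-(propan-2-yl)-1,2,3,3a,4,5,6,7-octahydroazulen-6-yl 4-acetoxy-3-methoxybenzoate
Product: 21 (3S,3aS,4R,5S,6S)-3,4-dihydroxy-3,8-dimethyl-5-(propan-2-yl)-1,2,3,3a,4,5,6,7-octahydroazulen-6-yl 4-hydroxy-3-methoxybenzoate
Conditions: pyrrolidine, CH2Cl2, 0 °C
Reagents that add atoms: none
Why: Chemoselective aminolysis of the aryl acetate, which is far more electrophilic than the hindered secondary aroate, frees the phenol and gives the target without touching any stereocentre.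

**Compound list**

1 | 3-ethoxycyclopent-2-en-1-one | CCOC1=CC(=O)CC1 | starting material
2 | prop-1-en-2-ylmagnesium bromide | CC(=C)[Mg]Br | starting material
3 | bromomagnesium 3-ethoxy-1-(prop-1-en-2-yl)cyclopent-2-en-1-olate (not isolated) | CCOC1=CC(O[Mg]Br)(CC1)C(C)=C | intermediate
4 | 3-(prop-1-en-2-yl)cyclopent-2-en-1-one | CC(=C)C1=CC(=O)CC1 | intermediate
5 | 3-methylbutanal | CC(C)CC=O | starting material
6 | 1,3-benzodithiol-1-ium tetrafluoroborate | F[B-](F)(F)F.c1ccc2c(c1)sc[s+]2 | starting material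
7 | (2S)-2-(2H-1,3-benzodithiol-2-yl)-3-methylbutanal (not isolated) | S1c2ccccc2SC1[C@@H](C(C)C)C=O | intermediate
8 | (2S)-2-(2H-1,3-benzodithiol-2-yl)-3-methylbutan-1-ol | S1c2ccccc2SC1[C@@H](C(C)C)CO | intermediate
9 | tert-butyl{[(2S)-2-(2H-1,3-benzodithiol-2-yl)-3-methylbutyl]oxy}dimethylsilane | S1c2ccccc2SC1[C@@H](C(C)C)CO[Si](C)(C)C(C)(C)C | intermediate
10 | 2-lithio derivative of 9 (not isolated) | [Li]C1(Sc2ccccc2S1)[C@@H](C(C)C)CO[Si](C)(C)C(C)(C)C | intermediate
11 | lithium dienolate of 12, O-lithio 3-alkylidenecyclopent-1-en-1-olate (not isolated) | [Li]OC1=CC(CC1)=C(C)CC1(Sc2ccccc2S1)[C@@H](C(C)C)CO[Si](C)(C)C(C)(C)C | intermediate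
12 | 3-{1-[2-((2S)-1-{[tert-butyl(dimethyl)silyl]oxy}-3-methylbutan-2-yl)-2H-1,3-benzodithiol-2-yl]propan-2-yl}cyclopent-2-en-1-one (both epimers at the propan-2-yl carbon) | O=C1C=C(CC1)C(C)CC1(Sc2ccccc2S1)[C@@H](C(C)C)CO[Si](C)(C)C(C)(C)C | intermediate
13 | (1S)-3-{1-[2-((2S)-1-{[tert-butyl(dimethyl)silyl]oxy}-3-methylbutan-2-yl)-2H-1,3-benzodithiol-2-yl]propan-2-yl}-1-methylcyclopent-2-en-1-ol | C[C@@]1(O)C=C(CC1)C(C)CC1(Sc2ccccc2S1)[C@@H](C(C)C)CO[Si](C)(C)C(C)(C)C | intermediate
14 | (1S)-3-{1-[2-((2S)-1-hydroxy-3-methylbutan-2-yl)-2H-1,3-benzodithiol-2-yl]propan-2-yl}-1-methylcyclopent-2-en-1-ol | C[C@@]1(O)C=C(CC1)C(C)CC1(Sc2ccccc2S1)[C@@H](C(C)C)CO | intermediate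
15 | (2S)-2-{2-[2-((3S)-3-hydroxy-3-methylcyclopent-1-en-1-yl)propyl]-2H-1,3-benzodithiol-2-yl}-3-methylbutanal | C[C@@]1(O)C=C(CC1)C(C)CC1(Sc2ccccc2S1)[C@@H](C(C)C)C=O | intermediate
16 | (3S,3aS,4S,5S)-3,8-dimethyl-5-(propan-2-yl)-2,3,3a,4,5,7-hexahydro-1H-spiro[azulene-6,2'-[1,3]benzodithiole]-3,4-diol | CC1=C2CC[C@](C)(O)[C@@H]2[C@H](O)[C@H](C(C)C)C3(C1)Sc1ccccc1S3 | intermediate
17 | (3S,3aS,4S,5S)-3,4-dihydroxy-3,8-dimethyl-5-(propan-2-yl)-2,3,3a,4,5,7-hexahydroazulen-6(1H)-one | CC1=C2CC[C@](C)(O)[C@@H]2[C@H](O)[C@H](C(C)C)C(=O)C1 | intermediate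
18 | (3S,3aS,4R,5R,6S)-3,8-dimethyl-5-(propan-2-yl)-1,2,3,3a,4,5,6,7-octahydroazulene-3,4,6-triol | O[C@H]1CC(C)=C2CC[C@](C)(O)[C@@H]2[C@H](O)[C@@H]1C(C)C | intermediate
19 | 4-acetoxy-3-methoxybenzoic acid | CC(=O)Oc1ccc(cc1OC)C(=O)O | starting material
20 | (3S,3aS,4R,5S,6S)-3,4-dihydroxy-3,8-dimethyl-5-(propan-2-yl)-1,2,3,3a,4,5,6,7-octahydroazulen-6-yl 4-acetoxy-3-methoxybenzoate | COc1cc(C(=O)O[C@H]2CC(C)=C3CC[C@](C)(O)[C@@H]3[C@H](O)[C@@H]2C(C)C)ccc1OC(C)=O | intermediate
21 | (3S,3aS,4R,5S,6S)-3,4-dihydroxy-3,8-dimethyl-5-(propan-2-yl)-1,2,3,3a,4,5,6,7-octahydroazulen-6-yl 4-hydroxy-3-methoxybenzoate | COc1cc(C(=O)O[C@H]2CC(C)=C3CC[C@](C)(O)[C@@H]3[C@H](O)[C@@H]2C(C)C)ccc1O | target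

**Totals and risk**

Total step count: 12. Longest linear sequence: 11 steps (5 → 8 → 9 → 12 → 13 → 14 → 15 → 16 → 17 → 18 → 20 → 21).

The three steps most likely to fail are 4, 5 and 8.

Step 4 (the hindered lithio compound may add 1,2 or simply deprotonate the dienone). The fallback sets out from 4 and 9 and comes back at 13; it replaces the conjugate addition by an SN2 alkylation of the same acyl anion equivalent. Dienone 4 is methylated first, under the conditions of step 5 (ligand enantiomer as required), to (1S)-1-methyl-3-(prop-1-en-2-yl)cyclopent-2-en-1-ol F1. Hydroboration of the terminal alkene with 9-BBN, then NaOH/H2O2, gives (1S)-3-(1-hydroxypropan-2-yl)-1-methylcyclopent-2-en-1-ol F2. Iodine, PPh3 and imidazole convert the primary hydroxyl into (1S)-3-(1-iodopropan-2-yl)-1-methylcyclopent-2-en-1-ol F3. Alkylation of lithio compound 10 (2.2 equiv, made from 9 as in step 4) with F3 in THF/DMPU gives 13.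

Step 5 (the enantioselectivity of the methyl addition on this substrate is not assured). The fallback takes the carbinol centre from the chiral pool, sets out from 9 (as 10) and comes back at 13. Ozonolysis (O3, then Me2S) of the trisubstituted alkene of (3S)-3,7-dimethylocta-1,6-dien-3-ol F4 [(S)-linalool] gives (4S)-4-hydroxy-4-methylhex-5-enal F5. CBr4/PPh3 gives (3S)-7,7-dibromo-3-methylhepta-1,6-dien-3-ol F6. n-BuLi followed by MeI gives (3S)-3-methyloct-1-en-6-yn-3-ol F7. Ring-closing enyne metathesis with the second-generation Grubbs catalyst under ethylene gives the same dienol F1, which is carried through F2 and F3 and alkylated with 10 as described above to reach 13.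

Step 8 (the ene step may lose the hydrogen from the ring CH2 instead, or give the wrong C-4 epimer).

**Further compounds**

F1 | step 4 | (1S)-1-methyl-3-(prop-1-en-2-yl)cyclopent-2-en-1-ol | C[C@@]1(O)C=C(CC1)C(C)=C
F2 | step 4 | (1S)-3-(1-hydroxypropan-2-yl)-1-methylcyclopent-2-en-1-ol | C[C@@]1(O)C=C(CC1)C(C)CO
F3 | step 4 | (1S)-3-(1-iodopropan-2-yl)-1-methylcyclopent-2-en-1-ol | C[C@@]1(O)C=C(CC1)C(C)CI
F4 | step 5 | (3S)-3,7-dimethylocta-1,6-dien-3-ol | C=C[C@@](C)(O)CCC=C(C)C
F5 | step 5 | (4S)-4-hydroxy-4-methylhex-5-enal | C=C[C@@](C)(O)CCC=O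
F6 | step 5 | (3S)-7,7-dibromo-3-methylhepta-1,6-dien-3-ol | C=C[C@@](C)(O)CCC=C(Br)Br
F7 | step 5 | (3S)-3-methyloct-1-en-6-yn-3-ol | C=C[C@@](C)(O)CCC#CC
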